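(All runs are calculated on assumed constants.)

Starting material charged to a closed flask of constant volume is conserved: each part of it stands as itself or as something made from it. The flask asked for differs from the elm run in its catalyst charge and in its allowed time.

- elm: starting material 2 M; protic impurity 1 M; free catalyst 16 mM; run made earlier
- flask: starting material 2.0 M; protic impurity 1.00 M; free catalyst 11 mM; time 15 min

- elm (time / min: target / %): 0.250: 7.1; 0.667: 12.6; 1.33: 16.8; 2.00: 17.7; 2.50: 19.0; 4.00: 20.0; 5.00: 20.3

(standard deviation of a reading: 0.5 percentage points)

- the analysis behind the earlier runs scatters by 0.5 percentage points, standard deviation
- no earlier run changes the charge of free catalyst; that part of a forecast is a guess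

- the best time, 15 min at the latest, for target
- the amount of target, in percent of the starting material charged, at that time

Read as a division of that charge, the elm run gives a first hand estimate. Target reaches 20.3% at 5.00 min, and the last two readings differ by 0.3 percentage points, less than the scatter of 0.5 points. The readings follow target, so what takes the rest of the charge is unseen. This reckoning assumes that the rival path does not use the catalyst and freezes c(free catalyst) at its charge. Target's rate then scales with c(free catalyst) and the rival's does not.

Scaling the plateau directly by 0.688 gives 14.0% for the flask. That link is the weak one. What scales under these assumptions is target's part over the remainder, so the carried quantity is the partition odds per unit of catalyst, a selectivity factor: plateau share over the rest, divided by c(free catalyst), 0.0159 /mM. For the flask the odds become 0.175, and the share is 14.9%, which this reckoning commits to, on a plateau from about 5.00 min.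

The forecast, a separate judgement, gives 15.5% and puts the time at 15 min, on the ground that “No loss of target appears”.

The simulation gives 16.3% at 5.03 min.

    starting material + free catalyst ⇌ target + free catalyst, rate k1*[starting material]*[free catalyst] forward; the back reaction follows from the equilibrium constant (K = 18.0, k = 0.533 /M/s)
    target + free catalyst ⇌ isomer of the product + free catalyst, rate k2*[free catalyst]*[target] forward; the back reaction follows from the equilibrium constant (K = 0.210, k = 0.846 /M/s)
    free catalyst + target → spent catalyst (k = 0.00100 /M/s)
    starting material → uncatalysed product (k = 0.00810 /s)
    starting material + protic impurity → quenched substrate (k = 0.0887 /M/s)

The flask's peak stands above the 14.9% reckoned with the odds, and its target declines to 15.1% at 15.0 min. The neighbouring flask changes one setting, free catalyst at 6.60 mM, with the other charges and the time held. The same quantity gives it odds of 0.105 and a share of 9.51%. The neighbouring flask reaches 11.8%, again above the reckoning, and its target stands at 11.3% at 15.0 min.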